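**Retrosynthetic overview**

1. Ring B (the dearomatized ring) is numbered C1 (ring C=O), C2 (arylmethyl), C3 (C–O), C4 (quaternary), C5 (C–O), C6 (butanoyl); ring A is the hexanoyl arene. End game: acid/base deprotection ⇐ catalytic enantioselective dearomative prenylation at C4 ⇐ C6 butanoylation and one chelation-controlled de-ethylation of an aromatic ring B.
2. Key disconnection (benzannulation): aromatic ring B ⇒ an ynol ether carrying ring A on its propargylic CH2 (C2≡C3–OEt) + 3-ethoxy-2-methylcyclobut-2-enone (C1, C6, C5, C4). The alkyne is inserted into the C1–C4 σ-bond of the four-membered ring, so C1–C2 and C3–C4 are made in one thermal operation.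
3. Enabling feature: ring B is a six-membered carbocycle with oxygen on C1, C3, C5 and carbon groups on C2, C4, C6. Its C2–C3(O) edge is the retron of an ynol ether and its C4–C5(O)–C6–C1(O) chain that of a 3-alkoxyvinylketene. Joining C1 to C4 by a σ-bond stores that chain as a strained cyclobutenone whose ring opening drives the cascade.
4. Fragments: the ynol ether from phloroglucinol (acylation, 4-O-methylation, Mannich base, mesylation, benzylic chloride, Negishi alkynylation); the cyclobutenone from 1-ethoxyprop-1-yne and dichloroketene.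
5. Ring order: ring A is aromatic from the start; ring B is the only ring built (benzannulation) and is dearomatized when C4 becomes quaternary.

Key step: step 9

Remark: ring B of the target is a β-triketone with rapidly interconverting enol tautomers; the tautomer of the given SMILES is used throughout, and CIP descriptors at C4 are quoted for the tautomers drawn.

**Step 1**
Reactants: 1 phloroglucinol (benzene-1,3,5-triol)
Product: 2 1-(2,4,6-trihydroxyphenyl)hexan-1-one
Conditions: hexanoyl chloride, AlCl3, PhNO2/CH2Cl2, 0 °C → rt; aq. HCl work-up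
Reagents that add atoms: hexanoyl chloride, CCCCCC(=O)Cl
Why: Friedel–Crafts acylation of the highly activated triol; the first acyl group deactivates the ring, which should limit the reaction to mono-acylation.

**Step 2**
Reactants: 2 1-(2,4,6-trihydroxyphenyl)hexan-1-one
Product: 3 1-(2,6-dihydroxy-4-methoxyphenyl)hexan-1-one
Conditions: Me2SO4 (1.0 equiv), K2CO3 (1.0 equiv), acetone, rt
Reagents that add atoms: dimethyl sulfate, COS(=O)(=O)OC
Why: Williamson O-methylation selective for the 4-hydroxyl, the only phenol not hydrogen-bonded to the ketone and the most acidic one; one equivalent of base and electrophile limits over-methylation.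

**Step 3**
Reactants: 3 1-(2,6-dihydroxy-4-methoxyphenyl)hexan-1-one
Product: 4 1-{3-[(dimethylamino)methyl]-2,6-dihydroxy-4-methoxyphenyl}hexan-1-one
Conditions: CH2(NMe2)2 (1.05 equiv), 1,4-dioxane, rt
Reagents that add atoms: bis(dimethylamino)methane, CN(C)CN(C)C
Why: Mannich aminomethylation at one of the two equivalent free ring positions with the preformed aminal, which avoids free formaldehyde and thus methylene-bridged dimers.

**Step 4**
Reactants: 4 1-{3-[(dimethylamino)methyl]-2,6-dihydroxy-4-methoxyphenyl}hexan-1-one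
Product: 5 1-{3-[(dimethylamino)methyl]-4-methoxy-2,6-bis(methanesulfonyloxy)phenyl}hexan-1-one
Conditions: MsCl (2.4 equiv), Et3N, CH2Cl2, 0 °C
Reagents that add atoms: methanesulfonyl chloride, CS(=O)(=O)Cl
Why: Sulfonylation of both phenols; the mesylates are inert to ketenes, Lewis acids and organozinc reagents, do not migrate, and deactivate ring A toward later electrophiles.

**Step 5**
Reactants: 5 1-{3-[(dimethylamino)methyl]-4-methoxy-2,6-bis(methanesulfonyloxy)phenyl}hexan-1-one
Product: 6 1-[3-(chloromethyl)-4-methoxy-2,6-bis(methanesulfonyloxy)phenyl]hexan-1-one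
Conditions: ClCO2Et (1.5 equiv), CH2Cl2, 0 °C → rt
Reagents that add atoms: ethyl chloroformate, CCOC(=O)Cl
Why: von Braun-type dealkylation: N-acylation gives an acylammonium ion that chloride should open at the benzylic carbon (benzyl is cleaved in preference to methyl).

**Step 6**
Reactants: 6 1-[3-(chloromethyl)-4-methoxy-2,6-bis(methanesulfonyloxy)phenyl]hexan-1-one
Product: 7 1-[3-(3-ethoxyprop-2-yn-1-yl)-4-methoxy-2,6-bis(methanesulfonyloxy)phenyl]hexan-1-one
Conditions: HC≡COEt, n-BuLi, THF, −78 °C; ZnCl2, → 0 °C; then 6, PdCl2(DPEphos) (3 mol %), THF, rt → 45 °C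
Reagents that add atoms: ethoxyacetylene, C#COCC
Why: Negishi coupling of a benzylic chloride with an alkynylzinc chloride; the zinc reagent tolerates the aryl ketone and the sulfonates, and the benzylpalladium intermediate has no β-hydrogen.

**Step 7**
Reactants: 8 1-ethoxyprop-1-yne
Product: 9 4,4-dichloro-3-ethoxy-2-methylcyclobut-2-en-1-one
Conditions: Cl3CCOCl, Zn–Cu couple, Et2O/DME, rt
Reagents that add atoms: trichloroacetyl chloride, ClC(Cl)(Cl)C(=O)Cl
Why: [2+2] cycloaddition of dichloroketene with the ynol ether; the nucleophilic methyl-bearing alkyne carbon bonds to the ketene carbonyl carbon, which fixes the 2-methyl-3-ethoxy pattern.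

**Step 8**
Reactants: 9 4,4-dichloro-3-ethoxy-2-methylcyclobut-2-en-1-one
Product: 10 3-ethoxy-2-methylcyclobut-2-en-1-one
Conditions: Zn dust, AcOH, TMEDA, EtOH, 0 °C → rt
Reagents that add atoms: none
Why: Reductive dechlorination of the α,α-dichloroketone by zinc under buffered conditions that should leave the vinylogous ester intact.

**Step 9**
Reactants: 7 1-[3-(3-ethoxyprop-2-yn-1-yl)-4-methoxy-2,6-bis(methanesulfonyloxy)phenyl]hexan-1-one; 10 3-ethoxy-2-methylcyclobut-2-en-1-one
Product: 15 1-{3-[(2,4-diethoxy-6-hydroxy-3-methylphenyl)methyl]-4-methoxy-2,6-bis(methanesulfonyloxy)phenyl}hexan-1-one, via vinylketene 11 (not isolated), via vinylcyclobutenone 12 (not isolated), via dienylketene 13 (not isolated), via cyclohexadienone 14 (not isolated)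
Conditions: 10 (2 equiv), toluene, 95 °C, sealed tube; then 110 °C
Reagents that add atoms: none
Why: Heating should open 10 by 4π-electrocyclic cleavage of its C(=O)–CH2 bond to vinylketene 11, whose C=C=O unit adds 7 in a regioselective [2+2] cycloaddition (arylmethyl-bearing alkyne carbon to the ketene carbonyl carbon, ethoxy-bearing alkyne carbon to the methyl-bearing ketene carbon) to give 12; a second 4π opening gives dienylketene 13, 6π-electrocyclization gives 14 and enolization gives phenol 15, so that in the net result the alkyne is inserted into the acyl–vinyl bond of 10 and the ring B bonds C1–C2 and C3–C4 are new. The closest known reaction type is the Danheiser benzannulation of cyclobutenones with alkoxy- or siloxyalkynes to resorcinol derivatives. Ring B is closed by thermal disrotatory 6π-electrocyclization of the dienylketene, which re-forms the C1–C6 bond that the first ring opening broke. No stereocentre is created, since 15 is aromatic; C4 becomes stereogenic only in step 12. The step needs the regiochemistry of the [2+2] event, secured by the polarization of ynol ether and ketene, and freedom from ketene traps, secured by the mesylated ring A phenols, by excess 10, and by keeping the first stage below the temperature at which ethyl ynol ethers fragment.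

**Step 10**
Reactants: 15 1-{3-[(2,4-diethoxy-6-hydroxy-3-methylphenyl)methyl]-4-methoxy-2,6-bis(methanesulfonyloxy)phenyl}hexan-1-one
Product: 16 1-{3-[(3-butanoyl-4,6-diethoxy-2-hydroxy-5-methylphenyl)methyl]-4-methoxy-2,6-bis(methanesulfonyloxy)phenyl}hexan-1-one
Conditions: butyryl chloride, TiCl4, CH2Cl2, −20 → 0 °C
Reagents that add atoms: butyryl chloride, CCCC(=O)Cl
Why: TiCl4-mediated ortho-acylation (Friedel–Crafts) of the phenol at the only unsubstituted position of electron-rich ring B; ring A is deactivated by its ketone and two sulfonates.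

**Step 11**
Reactants: 16 1-{3-[(3-butanoyl-4,6-diethoxy-2-hydroxy-5-methylphenyl)methyl]-4-methoxy-2,6-bis(methanesulfonyloxy)phenyl}hexan-1-one
Product: 17 1-{3-[(3-butanoyl-6-ethoxy-2,4-dihydroxy-5-methylphenyl)methyl]-4-methoxy-2,6-bis(methanesulfonyloxy)phenyl}hexan-1-one
Conditions: BCl3 (3 equiv), CH2Cl2, −20 → 20 °C; aq. work-up
Reagents that add atoms: none
Why: Chelation-assisted ether cleavage by BCl3: only the ethoxy group next to the butanoyl carbonyl (C5) is activated, while the ring A methoxy and the C3 ethoxy group, which have no neighbouring carbonyl, should survive.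

**Step 12**
Reactants: 17 1-{3-[(3-butanoyl-6-ethoxy-2,4-dihydroxy-5-methylphenyl)methyl]-4-methoxy-2,6-bis(methanesulfonyloxy)phenyl}hexan-1-one
Product: 18 (4S)-6-butanoyl-3-ethoxy-2-{[3-hexanoyl-6-methoxy-2,4-bis(methanesulfonyloxy)phenyl]methyl}-5-hydroxy-4-methyl-4-(3-methylbut-2-en-1-yl)cyclohexa-2,5-dien-1-one
Conditions: tert-butyl prenyl carbonate (1.05 equiv), Pd2(dba)3·CHCl3 (2.5 mol %), DACH-phenyl Trost ligand (7.5 mol %, enantiomer giving 18), toluene, 0 °C → rt
Reagents that add atoms: tert-butyl 3-methylbut-2-en-1-yl carbonate, CC(C)=CCOC(=O)OC(C)(C)C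
Why: Proposed new method: ionisation of the carbonate by the palladium–ligand catalyst gives a cationic π-prenyl complex and tert-butoxide, which deprotonates the acidic 2,6-dihydroxyaryl ketone 17; the delocalised phenoxide should attack the unsubstituted allyl terminus through C4, the ring carbon ortho to C5–O and para to C1–O that carries only a methyl group (C2 is shielded by the arylmethyl group, C6 carries the acyl group, and O-prenylation is reversible under the catalysis), and the chiral pocket should select one face of the planar nucleophile because the two flanks of C4 differ strongly (chelated C5 oxygen against C3–OEt), so that the ligand sets the configuration at C4 (the enantiomer that proves to deliver the (4S) product is taken); the closest known reaction types are the racemic base- or palladium-mediated dearomative C-prenylation of acylphloroglucinols and the palladium-catalysed asymmetric allylic dearomatization of naphthols.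

**Step 13**
Reactants: 18 (4S)-6-butanoyl-3-ethoxy-2-{[3-hexanoyl-6-methoxy-2,4-bis(methanesulfonyloxy)phenyl]methyl}-5-hydroxy-4-methyl-4-(3-methylbut-2-en-1-yl)cyclohexa-2,5-dien-1-one
Product: 20 elaphopilosin B, via triketone dimesylate 19 (not isolated)
Conditions: 2 M aq. HCl, THF, 40 °C; then NaOH, MeOH/H2O, 40 °C; cold 1 M HCl to pH 3
Reagents that add atoms: water, O
Why: Acid-catalysed hydrolysis of the vinylogous ester (addition–elimination at C3 of the protonated dienone) is run first, while ring A is still mesylated and cannot close a xanthene-type ether onto C3, then hydroxide cleaves the two aryl mesylates; the all-carbon quaternary centre cannot epimerize.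

**Compound list**

1 | phloroglucinol (benzene-1,3,5-triol) | Oc1cc(O)cc(O)c1 | starting material
2 | 1-(2,4,6-trihydroxyphenyl)hexan-1-one | CCCCCC(=O)c1c(O)cc(O)cc1O | intermediate
3 | 1-(2,6-dihydroxy-4-methoxyphenyl)hexan-1-one | CCCCCC(=O)c1c(O)cc(OC)cc1O | intermediate
4 | 1-{3-[(dimethylamino)methyl]-2,6-dihydroxy-4-methoxyphenyl}hexan-1-one | CCCCCC(=O)c1c(O)cc(OC)c(CN(C)C)c1O | intermediate
5 | 1-{3-[(dimethylamino)methyl]-4-methoxy-2,6-bis(methanesulfonyloxy)phenyl}hexan-1-one | CCCCCC(=O)c1c(OS(C)(=O)=O)cc(OC)c(CN(C)C)c1OS(C)(=O)=O | intermediate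
6 | 1-[3-(chloromethyl)-4-methoxy-2,6-bis(methanesulfonyloxy)phenyl]hexan-1-one | CCCCCC(=O)c1c(OS(C)(=O)=O)cc(OC)c(CCl)c1OS(C)(=O)=O | intermediate
7 | 1-[3-(3-ethoxyprop-2-yn-1-yl)-4-methoxy-2,6-bis(methanesulfonyloxy)phenyl]hexan-1-one | CCCCCC(=O)c1c(OS(C)(=O)=O)cc(OC)c(CC#COCC)c1OS(C)(=O)=O | intermediate
8 | 1-ethoxyprop-1-yne | CC#COCC | starting material
9 | 4,4-dichloro-3-ethoxy-2-methylcyclobut-2-en-1-one | O=C1C(C)=C(OCC)C1(Cl)Cl | intermediate
10 | 3-ethoxy-2-methylcyclobut-2-en-1-one | O=C1CC(OCC)=C1C | intermediate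
11 | 3-ethoxy-2-methylbuta-1,3-dien-1-one (vinylketene) | O=C=C(C)C(OCC)=C | intermediate (not isolated)
12 | 3-ethoxy-4-(1-ethoxyethenyl)-2-{[3-hexanoyl-6-methoxy-2,4-bis(methanesulfonyloxy)phenyl]methyl}-4-methylcyclobut-2-en-1-one | CCCCCC(=O)c1c(OS(C)(=O)=O)cc(OC)c(CC2=C(OCC)C(C)(C(OCC)=C)C2=O)c1OS(C)(=O)=O | intermediate (not isolated)
13 | 3,5-diethoxy-2-{[3-hexanoyl-6-methoxy-2,4-bis(methanesulfonyloxy)phenyl]methyl}-4-methylhexa-1,3,5-trien-1-one (dienylketene) | CCCCCC(=O)c1c(OS(C)(=O)=O)cc(OC)c(CC(=C=O)C(OCC)=C(C)C(OCC)=C)c1OS(C)(=O)=O | intermediate (not isolated)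
14 | 3,5-diethoxy-2-{[3-hexanoyl-6-methoxy-2,4-bis(methanesulfonyloxy)phenyl]methyl}-4-methylcyclohexa-2,4-dien-1-one | CCCCCC(=O)c1c(OS(C)(=O)=O)cc(OC)c(CC2=C(OCC)C(C)=C(OCC)CC2=O)c1OS(C)(=O)=O | intermediate (not isolated)
15 | 1-{3-[(2,4-diethoxy-6-hydroxy-3-methylphenyl)methyl]-4-methoxy-2,6-bis(methanesulfonyloxy)phenyl}hexan-1-one | CCCCCC(=O)c1c(OS(C)(=O)=O)cc(OC)c(Cc2c(O)cc(OCC)c(C)c2OCC)c1OS(C)(=O)=O | intermediate
16 | 1-{3-[(3-butanoyl-4,6-diethoxy-2-hydroxy-5-methylphenyl)methyl]-4-methoxy-2,6-bis(methanesulfonyloxy)phenyl}hexan-1-one | CCCCCC(=O)c1c(OS(C)(=O)=O)cc(OC)c(Cc2c(O)c(C(=O)CCC)c(OCC)c(C)c2OCC)c1OS(C)(=O)=O | intermediate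
17 | 1-{3-[(3-butanoyl-6-ethoxy-2,4-dihydroxy-5-methylphenyl)methyl]-4-methoxy-2,6-bis(methanesulfonyloxy)phenyl}hexan-1-one | CCCCCC(=O)c1c(OS(C)(=O)=O)cc(OC)c(Cc2c(O)c(C(=O)CCC)c(O)c(C)c2OCC)c1OS(C)(=O)=O | intermediate
18 | (4S)-6-butanoyl-3-ethoxy-2-{[3-hexanoyl-6-methoxy-2,4-bis(methanesulfonyloxy)phenyl]methyl}-5-hydroxy-4-methyl-4-(3-methylbut-2-en-1-yl)cyclohexa-2,5-dien-1-one (same spatial arrangement as the target; the descriptor differs only because the ethoxy group raises the CIP rank of C3) | CCCCCC(=O)c1c(OS(C)(=O)=O)cc(OC)c(CC2=C(OCC)[C@@](C)(CC=C(C)C)C(O)=C(C(=O)CCC)C2=O)c1OS(C)(=O)=O | intermediate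
19 | (4R)-6-butanoyl-2-{[3-hexanoyl-6-methoxy-2,4-bis(methanesulfonyloxy)phenyl]methyl}-3,5-dihydroxy-4-methyl-4-(3-methylbut-2-en-1-yl)cyclohexa-2,5-dien-1-one (triketone dimesylate) | CCCCCC(=O)c1c(OS(C)(=O)=O)cc(OC)c(CC2=C(O)[C@@](C)(CC=C(C)C)C(O)=C(C(=O)CCC)C2=O)c1OS(C)(=O)=O | intermediate (not isolated)
20 | elaphopilosin B, (4R)-6-butanoyl-2-[(3-hexanoyl-2,4-dihydroxy-6-methoxyphenyl)methyl]-3,5-dihydroxy-4-methyl-4-(3-methylbut-2-en-1-yl)cyclohexa-2,5-dien-1-one | CCCCCC(=O)c1c(O)cc(OC)c(CC2=C(O)[C@@](C)(CC=C(C)C)C(O)=C(C(=O)CCC)C2=O)c1O | target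

**Step count and risks**

Total: 13 steps. Longest linear sequence: 11 steps (steps 1–6 and 9–13).

Steps most likely to fail:

1. Step 12 (Proposed new method). What may go wrong: weak enantiofacial discrimination of the planar phenoxide, competing dearomatization at C2, O-prenylation that does not funnel to carbon, or a second allylation. Fallback: from 17, the stereocentre would be introduced without control by the classical dearomative C-prenylation of acylphloroglucinols (prenyl bromide, NaOMe, MeOH, 0 °C), which should give the racemic dienone F1. The conditions of step 13 should then lead through the racemic triketone dimesylate F2 to racemic elaphopilosin B F3. The enantiomers would be separated by preparative HPLC on a polysaccharide chiral stationary phase, which returns to the route at 20.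

2. Step 9. What may go wrong: thermal fragmentation of the ethyl ynol ether (retro-ene loss of ethylene to a ketene) before the alkoxy-stabilized cyclobutenone opens, and consumption of the vinylketene by dimerization or by O-acylation of the product phenol. Fallback: from 7, the same vinylketene 11 would be generated at room temperature by the diazo ketone (Wolff rearrangement) variant of the benzannulation. Acylation of metalated ethyl vinyl ether (t-BuLi) with N-methoxy-N-methylpropanamide should give 2-ethoxypent-1-en-3-one F4. Detrifluoroacetylative diazo transfer (LiN(SiMe3)2, CF3CO2CH2CF3, then MsN3, Et3N) should pass through the trifluoroacetyl ketone F5 to 4-diazo-2-ethoxypent-1-en-3-one F6. Irradiation of F6 and 7 with blue light (about 450 nm, CH2Cl2, rt; the aryl ketone of ring A does not absorb there) should give 11 and, by [2+2] cycloaddition, 12. Warming to 80–110 °C after 7 is consumed completes the sequence through 13 and 14 and returns to the route at 15.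

3. Step 13. What may go wrong: slow hydrolysis of the hindered C3 enol ether next to the quaternary centre, and acid-promoted cyclization of the prenyl chain onto the neighbouring enol oxygen when the acid stage is forced. Fallback: from 18, the ethyl group would be removed under aprotic conditions by O–CH2 cleavage instead of hydrolysis, with Me3SiI made in the flask (Me3SiCl, NaI, 2,6-di-tert-butylpyridine, MeCN, 0 °C) and a neutral aqueous work-up of the silyl enol ethers. This should give 19, and the NaOH stage of step 13 then returns to the route at 20. This fallback makes no new compound (F0).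

**Further compounds**

F1 | step 12 | racemic 6-butanoyl-3-ethoxy-2-{[3-hexanoyl-6-methoxy-2,4-bis(methanesulfonyloxy)phenyl]methyl}-5-hydroxy-4-methyl-4-(3-methylbut-2-en-1-yl)cyclohexa-2,5-dien-1-one | CCCCCC(=O)c1c(OS(C)(=O)=O)cc(OC)c(CC2=C(OCC)C(C)(CC=C(C)C)C(O)=C(C(=O)CCC)C2=O)c1OS(C)(=O)=O
F2 | step 12 | racemic triketone dimesylate | CCCCCC(=O)c1c(OS(C)(=O)=O)cc(OC)c(CC2=C(O)C(C)(CC=C(C)C)C(O)=C(C(=O)CCC)C2=O)c1OS(C)(=O)=O
F3 | step 12 | racemic elaphopilosin B | CCCCCC(=O)c1c(O)cc(OC)c(CC2=C(O)C(C)(CC=C(C)C)C(O)=C(C(=O)CCC)C2=O)c1O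
F4 | step 9 | 2-ethoxypent-1-en-3-one | C=C(OCC)C(=O)CC
F5 | step 9 | 2-ethoxy-6,6,6-trifluoro-4-methylhex-1-ene-3,5-dione | C=C(OCC)C(=O)C(C)C(=O)C(F)(F)F
F6 | step 9 | 4-diazo-2-ethoxypent-1-en-3-one | C=C(OCC)C(=O)C(C)=[N+]=[N-]
F0 | step 13 | none | none
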